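The heptaene is cut on both sides of its central E ethene unit, C15=C15' (carotenoid numbering; ring A is the hydroxylated ring C1–C6, ring B the cyclohexadiene ring C1'–C6'), because C14 and C14' are plain CH termini of two ring-bearing C19 trienyne halves. One pot then joins (E)-1,2-bis(tributylstannyl)ethene first to the ring B alkenyl iodide and afterwards to the ring A alkenyl iodide by two Stille couplings, forming C14'–C15' and C14–C15 and giving the target directly. Both precursors are geometrically defined (E)-alkenyl iodides; the ring A one keeps its (3R) hydroxyl free, which spares a final deprotection and gives the three possible heptaenes different polarity.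

Key step: step 16

Remark on the structure: the target SMILES encodes an all-E chain and R configuration at C3 of ring A (O > C2 > C4 > H); the route is planned for exactly this isomer.
Assumption: 2,6,6-trimethylcyclohex-2-en-1-one (1) and diethyl [3-(trimethylsilyl)prop-2-yn-1-yl]phosphonate (7) are taken as catalogue chemicals.

Step 1
Reactants: 1 2,6,6-trimethylcyclohex-2-en-1-one
Product: 3 2,6,6-trimethylcyclohexa-1,3-dien-1-yl trifluoromethanesulfonate (ring B dienyl triflate), via lithium dienolate 2 (not isolated)
Conditions: LiN(i-Pr)2 (1.1 equiv), THF, −78 °C; PhNTf2, −78 → 0 °C; aq. NH4Cl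
Reagents that add atoms: N-phenylbis(trifluoromethanesulfonimide) (PhNTf2), FC(F)(F)S(=O)(=O)N(c1ccccc1)S(=O)(=O)C(F)(F)F
Why: With C6 quaternary, the amide base can only abstract a γ-hydrogen at C4, and O-sulfonylation of the resulting linear dienolate by PhNTf2 (enol triflate formation) should give the 1,3-dienyl triflate that already holds both ring B double bonds.

Step 2
Reactants: 3 ring B dienyl triflate; 4 (E)-3-methylpent-2-en-4-yn-1-ol
Product: 5 (2E)-3-methyl-5-(2,6,6-trimethylcyclohexa-1,3-dien-1-yl)pent-2-en-4-yn-1-ol (ring B C15 alcohol)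
Conditions: Pd(PPh3)4 (5 mol %), CuI (10 mol %), i-Pr2NH, DMF, 25–45 °C, degassed
Reagents that add atoms: none
Why: Sonogashira coupling: the dienyl C–OTf bond adds to zerovalent palladium and the copper acetylide formed from 4 delivers the enynol, joining ring carbon C6' to C7' while the preset E geometry at C9'=C10' and the free hydroxyl are untouched.

Step 3
Reactants: 5 ring B C15 alcohol
Product: 6 (2E)-3-methyl-5-(2,6,6-trimethylcyclohexa-1,3-dien-1-yl)pent-2-en-4-ynal (ring B C15 aldehyde)
Conditions: MnO2 (activated, excess), CH2Cl2, 25 °C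
Reagents that add atoms: none
Why: Heterogeneous MnO2 oxidation of an allylic alcohol is neutral and stops at the aldehyde, so the enynal should form without E/Z isomerisation or harm to the ring diene.

Step 4
Reactants: 6 ring B C15 aldehyde; 7 diethyl [3-(trimethylsilyl)prop-2-yn-1-yl]phosphonate
Product: 8 trimethyl[(3E,5E)-6-methyl-8-(2,6,6-trimethylcyclohexa-1,3-dien-1-yl)octa-3,5-diene-1,7-diyn-1-yl]silane (ring B silyl dienediyne)
Conditions: 7, n-BuLi, THF/DMPU, −78 °C; then 6, −78 → 0 °C; aq. NH4Cl
Reagents that add atoms: none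
Why: Horner–Wadsworth–Emmons olefination: the lithiated propargylic phosphonate adds reversibly to the aldehyde and collapse through the trans-oxaphosphetane should favour the E alkene at C11'=C12', a better prospect for geometric purity than the corresponding phosphonium ylide.

Step 5
Reactants: 8 ring B silyl dienediyne
Product: 9 (3E,5E)-3-methyl-1-(2,6,6-trimethylcyclohexa-1,3-dien-1-yl)octa-3,5-diene-1,7-diyne (ring B terminal alkyne)
Conditions: K2CO3 (cat.), MeOH/THF, 25 °C
Reagents that add atoms: none
Why: Base-catalysed methanolysis of the alkynyl C–Si bond (protodesilylation) frees the terminal alkyne under conditions that leave the dienediyne and the ring diene alone.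

Step 6
Reactants: 9 ring B terminal alkyne
Product: 11 (1E,3E,5E)-1-iodo-2,6-dimethyl-8-(2,6,6-trimethylcyclohexa-1,3-dien-1-yl)octa-1,3,5-trien-7-yne (ring B C19 iodide), via alkenylalane 10 (not isolated)
Conditions: AlMe3 (3 equiv), Cp2ZrCl2 (0.5 equiv), CH2Cl2, 0 → 25 °C; then I2, THF, −30 → 0 °C, dark; aq. Na2S2O3/NaHCO3
Reagents that add atoms: trimethylaluminium, C[Al](C)C; iodine, II
Why: Negishi zirconium-catalysed methylalumination adds CH3 and Al syn across the terminal alkyne with methyl on the internal carbon C13' (the hindered, disubstituted C7'≡C8' alkyne reacts far more slowly), and iodinolysis of the C–Al bond with retention should give the E iodide.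

Step 7
Reactants: 12 ketoisophorone (2,6,6-trimethylcyclohex-2-ene-1,4-dione)
Product: 13 (6R)-2,2,6-trimethylcyclohexane-1,4-dione ((6R)-levodione)
Conditions: baker's yeast (Saccharomyces cerevisiae), sucrose, H2O, 30 °C; stopped when 12 is consumed
Reagents that add atoms: none
Why: Whole-cell biocatalytic conjugate reduction: the enoate reductase of fermenting yeast adds hydride and a proton across the electron-poor C=C, and the enzyme's facial preference sets the methyl-bearing stereocentre as R.

Step 8
Reactants: 13 (6R)-levodione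
Product: 14 (4R,6R)-4-hydroxy-2,2,6-trimethylcyclohexan-1-one ((4R,6R)-actinol, hydroxyl trans to the C6 methyl)
Conditions: LiBH(s-Bu)3, THF, −78 °C; then H2O2, pH 7 phosphate buffer, 0 °C
Reagents that add atoms: none
Why: Substrate-controlled hydride reduction: the C1 carbonyl is shielded by three flanking methyl groups so only C4 reacts, and because the axial C2 methyl blocks axial approach the bulky borohydride attacks equatorially to give the axial alcohol trans to the equatorial C6 methyl, that is 4R; any cis epimer is removed here by chromatography or crystallisation, since it would become the enantiomeric series once C6 is planar.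

Step 9
Reactants: 14 (4R,6R)-actinol
Product: 15 (4R,6R)-4-(tert-butyldimethylsilyloxy)-2,2,6-trimethylcyclohexan-1-one
Conditions: TBSCl, imidazole, DMF, 25 °C
Reagents that add atoms: tert-butyldimethylsilyl chloride, CC(C)(C)[Si](C)(C)Cl
Why: Imidazole-promoted silylation of the secondary alcohol gives a silyl ether that withstands the amide base, the palladium coupling and the olefination to come.

Step 10
Reactants: 15 silyl-protected actinol
Product: 17 (4R)-4-(tert-butyldimethylsilyloxy)-2,6,6-trimethylcyclohex-1-en-1-yl trifluoromethanesulfonate (ring A enol triflate), via lithium enolate 16 (not isolated)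
Conditions: LiN(i-Pr)2 (1.2 equiv), THF, −78 °C; PhNTf2, −78 → 25 °C; aq. NH4Cl
Reagents that add atoms: N-phenylbis(trifluoromethanesulfonimide) (PhNTf2), FC(F)(F)S(=O)(=O)N(c1ccccc1)S(=O)(=O)C(F)(F)F
Why: C6 carries the only α-hydrogen, so deprotonation gives a single tetrasubstituted enolate and O-sulfonylation with PhNTf2 (enol triflate formation) fixes the future C5=C6 double bond of ring A; the C6 stereocentre is erased on purpose while the silyloxy-bearing centre, now the only one, stays R.

Step 11
Reactants: 17 ring A enol triflate; 4 (E)-3-methylpent-2-en-4-yn-1-ol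
Product: 18 (2E)-5-[(4R)-4-(tert-butyldimethylsilyloxy)-2,6,6-trimethylcyclohex-1-en-1-yl]-3-methylpent-2-en-4-yn-1-ol (ring A C15 alcohol)
Conditions: Pd(PPh3)4 (5 mol %), CuI (10 mol %), i-Pr2NH, DMF, 25–45 °C, degassed
Reagents that add atoms: none
Why: Sonogashira coupling as in step 2, here on the tetrasubstituted cyclohexenyl triflate, forms the C6–C7 bond and brings in C7–C11 with the E geometry of C9=C10 preset.

Step 12
Reactants: 18 ring A C15 alcohol
Product: 19 (2E)-5-[(4R)-4-(tert-butyldimethylsilyloxy)-2,6,6-trimethylcyclohex-1-en-1-yl]-3-methylpent-2-en-4-ynal (ring A C15 aldehyde)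
Conditions: MnO2 (activated, excess), CH2Cl2, 25 °C
Reagents that add atoms: none
Why: Selective MnO2 oxidation of the allylic alcohol, as in step 3, should give the enynal without touching the silyl ether or the alkene geometry.

Step 13
Reactants: 19 ring A C15 aldehyde; 7 diethyl [3-(trimethylsilyl)prop-2-yn-1-yl]phosphonate
Product: 20 tert-butyldimethyl({(1R)-3,5,5-trimethyl-4-[(3E,5E)-3-methyl-8-(trimethylsilyl)octa-3,5-diene-1,7-diyn-1-yl]cyclohex-3-en-1-yl}oxy)silane (ring A bis-silyl dienediyne)
Conditions: 7, n-BuLi, THF/DMPU, −78 °C; then 19, −78 → 0 °C; aq. NH4Cl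
Reagents that add atoms: none
Why: Horner–Wadsworth–Emmons olefination as in step 4 should build C11=C12 with E geometry and install the silyl-capped C13≡C14 alkyne.

Step 14
Reactants: 20 ring A bis-silyl dienediyne
Product: 21 (1R)-3,5,5-trimethyl-4-[(3E,5E)-3-methylocta-3,5-diene-1,7-diyn-1-yl]cyclohex-3-en-1-ol (ring A hydroxy terminal alkyne)
Conditions: Bu4NF (3 equiv), THF, 0 → 25 °C; aq. NH4Cl
Reagents that add atoms: none
Why: Fluoride-induced desilylation, driven by the strong Si–F bond, cleaves the alkynyl C–Si bond and the silyl ether in one operation, so the terminal alkyne and the free C3 hydroxyl wanted in the coupling partner appear together.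

Step 15
Reactants: 21 ring A hydroxy terminal alkyne
Product: 23 (1R)-4-[(3E,5E,7E)-8-iodo-3,7-dimethylocta-3,5,7-trien-1-yn-1-yl]-3,5,5-trimethylcyclohex-3-en-1-ol (ring A C19 iodide), via alkenylalane 22 (not isolated)
Conditions: AlMe3 (4 equiv), Cp2ZrCl2 (0.5 equiv), CH2Cl2, 0 → 25 °C; then I2, THF, −30 → 0 °C, dark; aq. Na2S2O3/NaHCO3
Reagents that add atoms: trimethylaluminium, C[Al](C)C; iodine, II
Why: Negishi carboalumination as in step 6, with one extra equivalent of AlMe3 turning the hydroxyl into an inert dimethylaluminium alkoxide that is hydrolysed on work-up, followed by iodinolysis with retention to the E iodide; the stereocentre is not involved.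

Step 16
Reactants: 11 ring B C19 iodide; 24 (E)-1,2-bis(tributylstannyl)ethene; 23 ring A C19 iodide
Product: 26 (3R)-3',4',7,8,7',8'-hexadehydro-β,β-caroten-3-ol (all-E; target CNP0250213.1), via dienylstannane 25 (not isolated)
Conditions: Pd2(dba)3 (5 mol %), AsPh3 (40 mol %), degassed NMP, 25 °C, Ar, dark: 11 (1.0 equiv) added slowly to 24 (1.0 equiv); after 11 is consumed, 23 (1.0 equiv), 25 → 40 °C; chromatography cold and in the dark
Reagents that add atoms: none
Why: Oxidative addition of the C14'–I bond of 11 to zerovalent palladium (from Pd2(dba)3 and AsPh3), transfer of one stannylvinyl terminus of 24 from tin to palladium and reductive elimination give dienylstannane 25, after which the same cycle engages the C14–I bond of 23 and the remaining C–Sn bond. The closest known reaction type is the Stille coupling of alkenyl iodides with (E)-1,2-bis(tributylstannyl)ethene used as a two-ended linchpin for conjugated polyenes, here with two different iodides added one after the other. No ring is closed and no stereocentre is formed; the (3R) centre of ring A is remote and untouched, and since every elementary step retains alkene geometry, the E configuration of the linchpin and of C13=C14 and C13'=C14' is carried into the heptaene. The selectivity needed is hetero- over homo-capping, which rests on slow addition of 11 to the full charge of 24 before one equivalent of 23 is introduced, while the free C3 hydroxyl makes the hydrocarbon and diol homo-capped heptaenes chromatographically distinct from the mono-ol. Chemoselectivity comes from the substrates themselves, because only the two alkenyl C–I bonds react with zerovalent palladium under these neutral, base-free conditions, leaving the hydroxyl, both enyne units and the ring B diene alone.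

Compound list
1 | 2,6,6-trimethylcyclohex-2-en-1-one | CC1=CCCC(C)(C)C1=O | starting material
2 | lithium 2,6,6-trimethylcyclohexa-1,3-dien-1-olate (lithium dienolate, not isolated) | [Li]OC1=C(C)C=CCC1(C)C | intermediate
3 | 2,6,6-trimethylcyclohexa-1,3-dien-1-yl trifluoromethanesulfonate (ring B dienyl triflate) | CC1=C(OS(=O)(=O)C(F)(F)F)C(C)(C)CC=C1 | intermediate
4 | (E)-3-methylpent-2-en-4-yn-1-ol | C#C/C(C)=C/CO | starting material
5 | (2E)-3-methyl-5-(2,6,6-trimethylcyclohexa-1,3-dien-1-yl)pent-2-en-4-yn-1-ol (ring B C15 alcohol) | CC1=C(C#C/C(C)=C/CO)C(C)(C)CC=C1 | intermediate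
6 | (2E)-3-methyl-5-(2,6,6-trimethylcyclohexa-1,3-dien-1-yl)pent-2-en-4-ynal (ring B C15 aldehyde) | CC1=C(C#C/C(C)=C/C=O)C(C)(C)CC=C1 | intermediate
7 | diethyl [3-(trimethylsilyl)prop-2-yn-1-yl]phosphonate | CCOP(=O)(CC#C[Si](C)(C)C)OCC | starting material
8 | trimethyl[(3E,5E)-6-methyl-8-(2,6,6-trimethylcyclohexa-1,3-dien-1-yl)octa-3,5-diene-1,7-diyn-1-yl]silane (ring B silyl dienediyne) | CC1=C(C#C/C(C)=C/C=C/C#C[Si](C)(C)C)C(C)(C)CC=C1 | intermediate
9 | (3E,5E)-3-methyl-1-(2,6,6-trimethylcyclohexa-1,3-dien-1-yl)octa-3,5-diene-1,7-diyne (ring B terminal alkyne) | CC1=C(C#C/C(C)=C/C=C/C#C)C(C)(C)CC=C1 | intermediate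
10 | dimethyl[(1E,3E,5E)-2,6-dimethyl-8-(2,6,6-trimethylcyclohexa-1,3-dien-1-yl)octa-1,3,5-trien-7-yn-1-yl]alumane (ring B alkenylalane, not isolated) | CC1=C(C#C/C(C)=C/C=C/C(C)=C/[Al](C)C)C(C)(C)CC=C1 | intermediate
11 | (1E,3E,5E)-1-iodo-2,6-dimethyl-8-(2,6,6-trimethylcyclohexa-1,3-dien-1-yl)octa-1,3,5-trien-7-yne (ring B C19 iodide) | CC1=C(C#C/C(C)=C/C=C/C(C)=C/I)C(C)(C)CC=C1 | intermediate
12 | ketoisophorone (2,6,6-trimethylcyclohex-2-ene-1,4-dione) | CC1=CC(=O)CC(C)(C)C1=O | starting material
13 | (6R)-2,2,6-trimethylcyclohexane-1,4-dione ((6R)-levodione) | C[C@@H]1CC(=O)CC(C)(C)C1=O | intermediate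
14 | (4R,6R)-4-hydroxy-2,2,6-trimethylcyclohexan-1-one ((4R,6R)-actinol) | C[C@@H]1C[C@@H](O)CC(C)(C)C1=O | intermediate
15 | (4R,6R)-4-(tert-butyldimethylsilyloxy)-2,2,6-trimethylcyclohexan-1-one | C[C@@H]1C[C@@H](O[Si](C)(C)C(C)(C)C)CC(C)(C)C1=O | intermediate
16 | lithium (4R)-4-(tert-butyldimethylsilyloxy)-2,6,6-trimethylcyclohex-1-en-1-olate (lithium enolate, not isolated) | [Li]OC1=C(C)C[C@@H](O[Si](C)(C)C(C)(C)C)CC1(C)C | intermediate
17 | (4R)-4-(tert-butyldimethylsilyloxy)-2,6,6-trimethylcyclohex-1-en-1-yl trifluoromethanesulfonate (ring A enol triflate) | O=S(=O)(OC1=C(C)C[C@@H](O[Si](C)(C)C(C)(C)C)CC1(C)C)C(F)(F)F | intermediate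
18 | (2E)-5-[(4R)-4-(tert-butyldimethylsilyloxy)-2,6,6-trimethylcyclohex-1-en-1-yl]-3-methylpent-2-en-4-yn-1-ol (ring A C15 alcohol) | OC/C=C(\C)C#CC1=C(C)C[C@@H](O[Si](C)(C)C(C)(C)C)CC1(C)C | intermediate
19 | (2E)-5-[(4R)-4-(tert-butyldimethylsilyloxy)-2,6,6-trimethylcyclohex-1-en-1-yl]-3-methylpent-2-en-4-ynal (ring A C15 aldehyde) | O=C/C=C(\C)C#CC1=C(C)C[C@@H](O[Si](C)(C)C(C)(C)C)CC1(C)C | intermediate
20 | tert-butyldimethyl({(1R)-3,5,5-trimethyl-4-[(3E,5E)-3-methyl-8-(trimethylsilyl)octa-3,5-diene-1,7-diyn-1-yl]cyclohex-3-en-1-yl}oxy)silane (ring A bis-silyl dienediyne) | C[Si](C)(C)C#C/C=C/C=C(\C)C#CC1=C(C)C[C@@H](O[Si](C)(C)C(C)(C)C)CC1(C)C | intermediate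
21 | (1R)-3,5,5-trimethyl-4-[(3E,5E)-3-methylocta-3,5-diene-1,7-diyn-1-yl]cyclohex-3-en-1-ol (ring A hydroxy terminal alkyne) | C#C/C=C/C=C(\C)C#CC1=C(C)C[C@@H](O)CC1(C)C | intermediate
22 | dimethylaluminium alkoxide of (1R)-4-[(3E,5E,7E)-8-(dimethylalumanyl)-3,7-dimethylocta-3,5,7-trien-1-yn-1-yl]-3,5,5-trimethylcyclohex-3-en-1-ol (ring A alkenylalane, not isolated) | C[Al](C)/C=C(C)/C=C/C=C(\C)C#CC1=C(C)C[C@@H](O[Al](C)C)CC1(C)C | intermediate
23 | (1R)-4-[(3E,5E,7E)-8-iodo-3,7-dimethylocta-3,5,7-trien-1-yn-1-yl]-3,5,5-trimethylcyclohex-3-en-1-ol (ring A (3R)-hydroxy C19 iodide) | I/C=C(C)/C=C/C=C(\C)C#CC1=C(C)C[C@@H](O)CC1(C)C | intermediate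
24 | (E)-1,2-bis(tributylstannyl)ethene | CCCC[Sn](CCCC)(CCCC)/C=C/[Sn](CCCC)(CCCC)CCCC | starting material
25 | tributyl[(1E,3E,5E,7E)-4,8-dimethyl-10-(2,6,6-trimethylcyclohexa-1,3-dien-1-yl)deca-1,3,5,7-tetraen-9-yn-1-yl]stannane (dienylstannane, not isolated) | CC1=C(C#C/C(C)=C/C=C/C(C)=C/C=C/[Sn](CCCC)(CCCC)CCCC)C(C)(C)CC=C1 | intermediate
26 | (3R)-3',4',7,8,7',8'-hexadehydro-β,β-caroten-3-ol, all-E (CNP0250213.1) | CC1=C(C#C/C(C)=C/C=C/C(C)=C/C=C/C=C(C)/C=C/C=C(\C)C#CC2=C(C)C[C@@H](O)CC2(C)C)C(C)(C)CC=C1 | target

Total step count: 16.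
Longest linear sequence: 10 steps (steps 7 to 16, ketoisophorone to the target).

Steps most likely to fail

First, step 16, the double Stille coupling. The first iodide may react at both tin termini of 24 before the second iodide is added, unreacted 24 may then cap 23 twice, and the heptaene may undergo E/Z scrambling under palladium and light during the second stage. The fallback sets out from 11 and changes the linchpin to the boron–tin ethene (E)-4,4,5,5-tetramethyl-2-[2-(tributylstannyl)ethenyl]-1,3,2-dioxaborolane. Base-free Stille coupling (Pd2(dba)3, AsPh3, NMP, 25 °C) engages only its tin end and should give the isolable ring B tetraenynyl pinacol boronate F1. F1 is then joined to 23 by Suzuki–Miyaura coupling (Pd(PPh3)4, aq. K3PO4, THF, 25–40 °C), which comes back to the route at 26. The two ends of this linchpin need different activation, so cross-capping is enforced by the reagent and no longer by stoichiometry.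

Second, step 15, the methylalumination–iodination of the hydroxy dienediyne. Carbometalation may stall or also attack the internal C7≡C8 alkyne, the alkenyl–aluminium bond may be protonated before iodine arrives, and iodine may isomerise the triene. The fallback sets out from aldehyde 19 and brings the iodoalkene in ready-made. (E)-3-Iodo-2-methylprop-2-en-1-ol F2, the methylalumination–iodination product of propargyl alcohol (the same reaction on a simple, forgiving substrate), is converted by Appel bromination (CBr4, PPh3, CH2Cl2) into (E)-3-bromo-1-iodo-2-methylprop-1-ene F3. Arbuzov reaction (P(OEt)3, 100 °C) then gives diethyl [(2E)-3-iodo-2-methylprop-2-en-1-yl]phosphonate F4. Horner–Wadsworth–Emmons reaction of F4 (NaN(SiMe3)2, THF, −78 → 0 °C) with 19 should give the silyl-protected ring A C19 iodide F5, and Bu4NF in THF removes the silyl ether, coming back to the route at 23. The same reagent F4 with aldehyde 6 would lead straight to 11 should step 6 suffer in the same way.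

Third, step 13, the olefination that builds C11=C12. E-selectivity may erode, giving a geometric mixture that is hard to separate at the dienediyne stage. The fallback sets out from 19: Takai iodo-olefination (CrCl2, CHI3, THF, 0 °C), a reaction type that favours E alkenyl iodides from enals, should give the (3E,5E)-dienyl iodide F6. Sonogashira coupling of F6 with trimethylsilylacetylene (Pd(PPh3)4, CuI, i-Pr2NH, 25 °C) comes back to the route at 20.

Further compounds
F1 | step 16 | 2-[(1E,3E,5E,7E)-4,8-dimethyl-10-(2,6,6-trimethylcyclohexa-1,3-dien-1-yl)deca-1,3,5,7-tetraen-9-yn-1-yl]-4,4,5,5-tetramethyl-1,3,2-dioxaborolane (ring B tetraenynyl pinacol boronate) | CC1=C(C#C/C(C)=C/C=C/C(C)=C/C=C/B2OC(C)(C)C(C)(C)O2)C(C)(C)CC=C1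
F2 | step 15 | (E)-3-iodo-2-methylprop-2-en-1-ol | OC/C(C)=C/I
F3 | step 15 | (E)-3-bromo-1-iodo-2-methylprop-1-ene | BrC/C(C)=C/I
F4 | step 15 | diethyl [(2E)-3-iodo-2-methylprop-2-en-1-yl]phosphonate | CCOP(=O)(C/C(C)=C/I)OCC
F5 | step 15 | tert-butyl({(1R)-4-[(3E,5E,7E)-8-iodo-3,7-dimethylocta-3,5,7-trien-1-yn-1-yl]-3,5,5-trimethylcyclohex-3-en-1-yl}oxy)dimethylsilane (silyl-protected ring A C19 iodide) | I/C=C(C)/C=C/C=C(\C)C#CC1=C(C)C[C@@H](O[Si](C)(C)C(C)(C)C)CC1(C)C
F6 | step 13 | tert-butyl({(1R)-4-[(3E,5E)-6-iodo-3-methylhexa-3,5-dien-1-yn-1-yl]-3,5,5-trimethylcyclohex-3-en-1-yl}oxy)dimethylsilane ((3E,5E)-dienyl iodide) | I/C=C/C=C(\C)C#CC1=C(C)C[C@@H](O[Si](C)(C)C(C)(C)C)CC1(C)C
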